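The depside ester is cut last, leaving ring A as benzyl 2-heptyl-4,6-dihydroxybenzoate. Ring A (C1 carboxyl, C2 heptyl, C4 and C6 oxygens) has the oxidation pattern of a 4-carboxy-5-heptylcyclohexane-1,3-dione: the carboxyl carbon sits beside one carbonyl only, and the heptyl group is on an sp3 carbon. A Michael–Claisen annulation of benzyl acetoacetate with benzyl (E)-dec-2-enoate forms the C1–C2 and C4–C5 bonds and the six-membered ring in one operation; the precursors are simply these two benzyl esters. Late dehydrogenation, 4-O-acylation with dibenzyl-protected orsellinic acid and a single hydrogenolysis finish the route.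

Key step: step 2

Remark: the target is achiral. Ring A is the heptyl-bearing benzoic acid ring (C1 carboxyl, C2 heptyl, C4 depside oxygen, C6 hydroxyl) and ring B is the orsellinoyl ring. Compound 5 is written as the enol (vinylogous acid) tautomer of the 2,4-dione and carries its own cyclohexene numbering.

Step 1
Reactants: 1 (E)-dec-2-enoic acid
Product: 2 benzyl (E)-dec-2-enoate
Conditions: BnBr (1.05 equiv), K2CO3, DMF, rt
Reagents that add atoms: benzyl bromide, BrCc1ccccc1
Why: SN2 O-alkylation of the potassium carboxylate by benzyl bromide should run cleanly at room temperature, under conditions too mild to isomerise or deconjugate the E-enoate.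

Step 2
Reactants: 3 benzyl acetoacetate (benzyl 3-oxobutanoate); 2 benzyl (E)-dec-2-enoate
Product: 5 benzyl trans-6-heptyl-2-hydroxy-4-oxocyclohex-2-ene-1-carboxylate (racemic), via dibenzyl 2-acetyl-3-heptylpentanedioate 4 (not isolated)
Conditions: NaH (1.1 equiv), BnOH (1.2 equiv), THF, 0 °C; 3, then 2, reflux; 1 M HCl, 0 °C
Reagents that add atoms: none
Why: The sodium enolate of 3 adds 1,4 to enoate 2, joining its central carbon to the heptyl-bearing carbon (ring-A C1–C2) to give keto diester 4 after proton transfer; equilibration then supplies the acetyl methyl enolate, which attacks the chain benzyl ester and expels benzyloxide (ring-A C4–C5), and deprotonation of the acidic dione (recovered on acidification) pulls the preceding equilibria forward. The closest known reaction type is the classical Michael addition–Claisen (Dieckmann-type) annulation of acetoacetates with alk-2-enoates to dihydroresorcylates. The ring closes by a 6-(enolendo)-exo-trig acyl substitution. The two stereocentres (C1 and C6 of 5) form as a racemate without absolute control, and reversible enolisation at the doubly activated C1–H should let the ester settle trans to the neighbouring heptyl group under thermodynamic control; both centres are erased in step 3. Only regiocontrol is needed: 1,4-addition of the soft enolate fixes heptyl next to the ester-bearing carbon, only the methyl enolate can reach the chain ester through a six-membered transition state (the central carbon would have to close a four-membered ring), and benzyloxide matched to benzyl esters makes any ester exchange degenerate.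

Step 3
Reactants: 5 benzyl trans-6-heptyl-2-hydroxy-4-oxocyclohex-2-ene-1-carboxylate
Product: 7 benzyl 2-heptyl-4,6-dihydroxybenzoate, via benzyl 3-bromo-6-heptyl-2-hydroxy-4-oxocyclohex-2-ene-1-carboxylate 6 (not isolated)
Conditions: Br2 (1.0 equiv), DMF, 0 °C to rt; then 60 °C
Reagents that add atoms: none
Why: Halogenation–dehydrohalogenation aromatisation: the enolised dione is brominated between its two carbonyls to give 6, whose bis-enol tautomer is a cyclohexa-1,4-diene with bromide and the C6 hydrogen in a 1,4-relationship, so loss of HBr on warming should give the resorcylate; one equivalent of bromine is consumed cold, before any phenol exists, to limit nuclear bromination.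

Step 4
Reactants: 8 orsellinic acid (2,4-dihydroxy-6-methylbenzoic acid)
Product: 9 benzyl 2,4-bis(benzyloxy)-6-methylbenzoate
Conditions: BnBr (3.5 equiv), K2CO3, DMF, rt then 60 °C
Reagents that add atoms: benzyl bromide, BrCc1ccccc1
Why: Carboxylate alkylation followed by Williamson etherification: the carboxylate is esterified first at room temperature (which removes the risk of decarboxylation), and gentle heating completes benzylation of the chelated 2-hydroxyl.

Step 5
Reactants: 9 benzyl 2,4-bis(benzyloxy)-6-methylbenzoate
Product: 10 2,4-bis(benzyloxy)-6-methylbenzoic acid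
Conditions: KOH, DMSO–H2O (4:1), 90 °C; then 2 M HCl, 0 °C
Reagents that add atoms: potassium hydroxide, [K+].[OH-]
Why: Saponification of the hindered benzoate needs forcing hydroxide conditions, which the benzyl aryl ethers tolerate, and cold acidification frees the acid.

Step 6
Reactants: 10 2,4-bis(benzyloxy)-6-methylbenzoic acid; 7 benzyl 2-heptyl-4,6-dihydroxybenzoate
Product: 12 benzyl 4-{[2,4-bis(benzyloxy)-6-methylbenzoyl]oxy}-2-heptyl-6-hydroxybenzoate, via 2,4-bis(benzyloxy)-6-methylbenzoic trifluoroacetic anhydride 11 (not isolated)
Conditions: (CF3CO)2O (3 equiv), toluene, rt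
Reagents that add atoms: none
Why: Mixed-anhydride esterification: trifluoroacetic anhydride converts 10 into acyl trifluoroacetate 11, which should acylate the free C4 hydroxyl of 7, while the C6 hydroxyl is held in a hydrogen bond to the ortho ester carbonyl and is far less nucleophilic.

Step 7
Reactants: 12 benzyl 4-{[2,4-bis(benzyloxy)-6-methylbenzoyl]oxy}-2-heptyl-6-hydroxybenzoate
Product: 13 4-[(2,4-dihydroxy-6-methylbenzoyl)oxy]-2-heptyl-6-hydroxybenzoic acid (CNP0227363.0)
Conditions: H2 (1 atm), 10% Pd/C, EtOAc, rt
Reagents that add atoms: none
Why: Catalytic hydrogenolysis should cleave the benzyl ester and both benzyl ethers under neutral conditions at room temperature, which spare the aryl ester (depside) bond and the decarboxylation-prone salicylic acid.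

Compound list
1 | (E)-dec-2-enoic acid | CCCCCCC/C=C/C(=O)O | starting material
2 | benzyl (E)-dec-2-enoate | CCCCCCC/C=C/C(=O)OCc1ccccc1 | intermediate
3 | benzyl acetoacetate (benzyl 3-oxobutanoate) | CC(=O)CC(=O)OCc1ccccc1 | starting material
4 | dibenzyl 2-acetyl-3-heptylpentanedioate (Michael adduct; racemic mixture of diastereomers, configuration not defined; not isolated) | CCCCCCCC(CC(=O)OCc1ccccc1)C(C(C)=O)C(=O)OCc1ccccc1 | intermediate
5 | benzyl trans-6-heptyl-2-hydroxy-4-oxocyclohex-2-ene-1-carboxylate (racemic; the 1S,6R enantiomer is drawn) | CCCCCCC[C@@H]1CC(=O)C=C(O)[C@H]1C(=O)OCc1ccccc1 | intermediate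
6 | benzyl trans-3-bromo-6-heptyl-2-hydroxy-4-oxocyclohex-2-ene-1-carboxylate (racemic, one enantiomer drawn; not isolated) | CCCCCCC[C@@H]1CC(=O)C(Br)=C(O)[C@H]1C(=O)OCc1ccccc1 | intermediate
7 | benzyl 2-heptyl-4,6-dihydroxybenzoate | CCCCCCCc1cc(O)cc(O)c1C(=O)OCc1ccccc1 | intermediate
8 | orsellinic acid (2,4-dihydroxy-6-methylbenzoic acid) | Cc1cc(O)cc(O)c1C(=O)O | starting material
9 | benzyl 2,4-bis(benzyloxy)-6-methylbenzoate | Cc1cc(OCc2ccccc2)cc(OCc2ccccc2)c1C(=O)OCc1ccccc1 | intermediate
10 | 2,4-bis(benzyloxy)-6-methylbenzoic acid | Cc1cc(OCc2ccccc2)cc(OCc2ccccc2)c1C(=O)O | intermediate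
11 | 2,4-bis(benzyloxy)-6-methylbenzoic trifluoroacetic anhydride (not isolated) | Cc1cc(OCc2ccccc2)cc(OCc2ccccc2)c1C(=O)OC(=O)C(F)(F)F | intermediate
12 | benzyl 4-{[2,4-bis(benzyloxy)-6-methylbenzoyl]oxy}-2-heptyl-6-hydroxybenzoate | CCCCCCCc1cc(OC(=O)c2c(C)cc(OCc3ccccc3)cc2OCc2ccccc2)cc(O)c1C(=O)OCc1ccccc1 | intermediate
13 | 4-[(2,4-dihydroxy-6-methylbenzoyl)oxy]-2-heptyl-6-hydroxybenzoic acid (CNP0227363.0) | CCCCCCCc1cc(OC(=O)c2c(C)cc(O)cc2O)cc(O)c1C(=O)O | target

Total step count: 7.
Longest linear sequence: 5 steps (steps 1, 2, 3, 6, 7); the two-step branch (steps 4, 5) joins at step 6.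

Steps most likely to fail

Step 2. Conjugate addition to the β-alkyl enoate may be slow enough that base-induced cleavage and self-condensation of the acetoacetate, or deconjugation of the enoate, use up the partners before the ring closes. The fallback sets out from 1 and returns at 5. Acid 1 would be coupled with N,O-dimethylhydroxylamine hydrochloride (EDC hydrochloride, Et3N, CH2Cl2) to give (E)-N-methoxy-N-methyldec-2-enamide F1. MeMgBr in THF at 0 °C with a cold aqueous HCl quench would then give (E)-undec-3-en-2-one F2, a much better Michael acceptor. F2 would be treated with dibenzyl malonate (O=C(CC(=O)OCc1ccccc1)OCc1ccccc1) and sodium benzyloxide (NaH, BnOH) in refluxing THF. The malonate adduct dibenzyl 2-(2-oxoundecan-4-yl)propanedioate F3 (not isolated) should close by attack of its methyl ketone enolate on one malonate ester, which gives 5 with heptyl again beside the ester-bearing carbon.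

Step 3. Nuclear bromination of the newly formed resorcinol ring, or bromide-induced loss of the benzyl ester followed by decarboxylation during the warm dehydrobromination, may erode the resorcylate. The fallback sets out from 5 and returns at 7; it aromatises without halogen and without a hydrogenolysable group, then reinstalls the carboxyl.
- Hydrogenolysis of 5 (H2, 10% Pd/C, EtOAc, rt) would give 6-heptyl-2-hydroxy-4-oxocyclohex-2-ene-1-carboxylic acid F4 (not isolated), a β-keto acid that loses CO2 on gentle warming to give 5-heptylcyclohexane-1,3-dione F5.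
- Catalytic dehydrogenation (10% Pd/C, refluxing mesitylene) would give 5-heptylbenzene-1,3-diol F6.
- Ortho-carboxylation with MeOMgOCO2Me in DMF at 120 °C, then cold dilute HCl, would give 2-heptyl-4,6-dihydroxybenzoic acid F7.
- Selective carboxylate benzylation (BnBr, KHCO3, DMF, rt) would give 7.

Step 6. Under the acidic mixed-anhydride conditions, Friedel–Crafts C-acylation of electron-rich ring A, acid-induced loss of the ortho benzyl ether of the acyl donor, or incomplete discrimination between the two hydroxyls may compete with the desired O-acylation. The fallback sets out from 10 and returns at 12. Acid 10 would be converted with oxalyl chloride and catalytic DMF in CH2Cl2 into 2,4-bis(benzyloxy)-6-methylbenzoyl chloride F8. F8 would then be combined with 7 under basic conditions (Et3N, catalytic DMAP, CH2Cl2, 0 °C to rt), where the more acidic, non-chelated C4 hydroxyl should be acylated and no electrophilic aromatic substitution is expected.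

Further compounds
F1 | step 2 | (E)-N-methoxy-N-methyldec-2-enamide | CCCCCCC/C=C/C(=O)N(C)OC
F2 | step 2 | (E)-undec-3-en-2-one | CCCCCCC/C=C/C(C)=O
F3 | step 2 | dibenzyl 2-(2-oxoundecan-4-yl)propanedioate (racemic, not isolated) | CCCCCCCC(CC(C)=O)C(C(=O)OCc1ccccc1)C(=O)OCc1ccccc1
F4 | step 3 | trans-6-heptyl-2-hydroxy-4-oxocyclohex-2-ene-1-carboxylic acid (racemic, one enantiomer drawn; not isolated) | CCCCCCC[C@@H]1CC(=O)C=C(O)[C@H]1C(=O)O
F5 | step 3 | 5-heptylcyclohexane-1,3-dione | CCCCCCCC1CC(=O)CC(=O)C1
F6 | step 3 | 5-heptylbenzene-1,3-diol | CCCCCCCc1cc(O)cc(O)c1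
F7 | step 3 | 2-heptyl-4,6-dihydroxybenzoic acid | CCCCCCCc1cc(O)cc(O)c1C(=O)O
F8 | step 6 | 2,4-bis(benzyloxy)-6-methylbenzoyl chloride | Cc1cc(OCc2ccccc2)cc(OCc2ccccc2)c1C(=O)Cl
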